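**Retrosynthetic overview**

- The strategy rests on ring A: a hexasubstituted benzene whose oxygens at C2, C4 and C6 alternate with carbon groups at C1 (butyryl), C3 (CH2 to the acetyl dienone ring B) and C5 (CH2 to the propionyl dienone ring C).
- Last disconnections: the five alkyl ethers (BCl3), the C1–butyryl bond (Friedel–Crafts acylation at the one free ring-A carbon) and the silyl groups.
- Key disconnection: ring-A bonds C4–C5 and C6–C1, with C3–C4 opened and re-closed. This gives 3-ethoxycyclobutenone 10 carrying ring B and siloxyalkyne 19 carrying ring C.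
- 10 comes from acetylfilicinic acid by Michael addition to benzyl acrylate, O-methylation, hydrogenolysis and ketene/ethoxyacetylene [2+2]. 19 comes from propionylfilicinic acid by C-propargylation, O-methylation, enol silylation and acetylide oxidation/silylation.
- Ring order: rings B and C first (dearomatising gem-dimethylation of the two acylphloroglucinols), then the cyclobutenone ring, then ring A.

Key step: step 11

**Assumptions**

- O-Methylation of the C-alkylated acylfilicinic acids is taken to give the 3,5-dimethoxy-6,6-dimethylcyclohexa-2,4-dienone isomers drawn; other enol-ether regioisomers would serve equally, since all are cleaved in step 14.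
- The silyl enol ether that masks the propionyl group (steps 9–11) is drawn Z; its geometry has no consequence, because the ketone returns in step 12.
- Compounds 10 and 23 are racemic; the target has no stereocentre.

**Route**

Step 1
Reactants: 1 1-(2,4,6-trihydroxyphenyl)ethan-1-one
Product: 2 2-acetyl-3,5-dihydroxy-6,6-dimethylcyclohexa-2,4-dien-1-one (acetylfilicinic acid)
Conditions: NaOMe (3.3 equiv), MeI (2.2 equiv), MeOH, 0 °C to rt; aq. HCl
Reagents that add atoms: iodomethane CI
Why: Exhaustive C-methylation of the phloroglucinol polyanion, in which the second methyl group enters the carbon that already bears one and so dearomatises the ring to the gem-dimethyl triketone (the standard preparation of acylfilicinic acids).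

Step 2
Reactants: 2 acetylfilicinic acid; 3 benzyl acrylate
Product: 4 benzyl 3-(5-acetyl-2,6-dihydroxy-3,3-dimethyl-4-oxocyclohexa-1,5-dien-1-yl)propanoate
Conditions: DBU (2.2 equiv), 3 (1.1 equiv), MeCN, rt to 50 °C; 1 M HCl
Reagents that add atoms: none
Why: Michael addition of the doubly deprotonated vinylogous acid through its only free ring carbon (between two enolised carbonyls) to the acrylate; the benzyl ester is used so that the acid can later be released without acid or base.

Step 3
Reactants: 4 benzyl ester with two free enols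
Product: 5 benzyl 3-(5-acetyl-2,6-dimethoxy-3,3-dimethyl-4-oxocyclohexa-1,5-dien-1-yl)propanoate
Conditions: TMSCHN2 (excess), MeOH/toluene, 0 °C to rt
Reagents that add atoms: trimethylsilyldiazomethane C[Si](C)(C)C=[N+]=[N-]
Why: Diazoalkane O-methylation of the two acidic enols, which removes the protons that would otherwise quench the ketene of step 5 and the siloxyalkyne of step 11.

Step 4
Reactants: 5 bis-methyl ether benzyl ester
Product: 6 3-(5-acetyl-2,6-dimethoxy-3,3-dimethyl-4-oxocyclohexa-1,5-dien-1-yl)propanoic acid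
Conditions: H2 (1 atm), Pd/C, EtOAc, rt
Reagents that add atoms: none
Why: Hydrogenolysis of the benzyl ester under neutral conditions, the tetrasubstituted push–pull double bonds of the dienone and the ketones being inert at 1 atm.

Step 5
Reactants: 6 propanoic acid; 7 ethoxyacetylene
Product: 10 4-[(5-acetyl-2,6-dimethoxy-3,3-dimethyl-4-oxocyclohexa-1,5-dien-1-yl)methyl]-3-ethoxycyclobut-2-en-1-one (racemic), via acid chloride 8 (not isolated), via ketene 9 (not isolated)
Conditions: 1-chloro-N,N,2-trimethylprop-1-en-1-amine (1.05 equiv), CH2Cl2, 0 °C to rt; then slow addition to 7 (5 equiv), Et3N (1.5 equiv), CH2Cl2, rt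
Reagents that add atoms: none
Why: Neutral acid chloride formation, dehydrochlorination to the aldoketene and ketene–ynol ether [2+2] cycloaddition, in which the nucleophilic terminal carbon of ethoxyacetylene bonds to the ketene carbonyl carbon so that ethoxy ends at C3 and the ring-B arm at C4 (the new C4 stereocentre is racemic and is destroyed in step 11).

Step 6
Reactants: 11 1-(2,4,6-trihydroxyphenyl)propan-1-one
Product: 12 3,5-dihydroxy-6,6-dimethyl-2-propanoylcyclohexa-2,4-dien-1-one (propionylfilicinic acid)
Conditions: NaOMe (3.3 equiv), MeI (2.2 equiv), MeOH, 0 °C to rt; aq. HCl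
Reagents that add atoms: iodomethane CI
Why: The same dearomatising gem-dimethylation of the phloroglucinol polyanion as in step 1.

Step 7
Reactants: 12 propionylfilicinic acid; 13 propargyl bromide
Product: 14 3,5-dihydroxy-6,6-dimethyl-2-propanoyl-4-(prop-2-yn-1-yl)cyclohexa-2,4-dien-1-one
Conditions: NaOMe (2.1 equiv), 13 (1.05 equiv), MeOH, 0 °C to rt; aq. HCl
Reagents that add atoms: none
Why: C-Alkylation of the dianion at its only free ring carbon by a soft propargylic halide in a protic solvent, the same site selectivity that operates in the C-methylation and C-prenylation of acylfilicinic acids.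

Step 8
Reactants: 14 C-propargylated propionylfilicinic acid
Product: 15 3,5-dimethoxy-6,6-dimethyl-2-propanoyl-4-(prop-2-yn-1-yl)cyclohexa-2,4-dien-1-one
Conditions: TMSCHN2 (excess), MeOH/toluene, 0 °C to rt
Reagents that add atoms: trimethylsilyldiazomethane C[Si](C)(C)C=[N+]=[N-]
Why: Diazoalkane O-methylation of both acidic enols, as in step 3, which leaves the alkyne and the ketones untouched.

Step 9
Reactants: 15 bis-methyl ether alkyne
Product: 16 3,5-dimethoxy-6,6-dimethyl-4-(prop-2-yn-1-yl)-2-[(Z)-1-(triisopropylsilyloxy)prop-1-en-1-yl]cyclohexa-2,4-dien-1-one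
Conditions: TIPSOTf (1.3 equiv), Et3N (2 equiv), CH2Cl2, 0 °C to rt
Reagents that add atoms: triisopropylsilyl trifluoromethanesulfonate CC(C)[Si](OS(=O)(=O)C(F)(F)F)(C(C)C)C(C)C
Why: Soft enolisation of the propionyl ketone (silyl dienol ether formation from a vinylogous-ester ketone) masks the only C–H more acidic than the alkyne, so that step 10 needs a single equivalent of base.

Step 10
Reactants: 16 silyl enol ether alkyne
Product: 19 3,5-dimethoxy-6,6-dimethyl-2-[(Z)-1-(triisopropylsilyloxy)prop-1-en-1-yl]-4-[3-(triisopropylsilyloxy)prop-2-yn-1-yl]cyclohexa-2,4-dien-1-one, via lithium acetylide 17 (not isolated), via lithium ynolate 18 (not isolated)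
Conditions: LiN(SiMe3)2 (1.1 equiv), THF, −78 °C; t-BuOOLi (from t-BuOOH and LiN(SiMe3)2, 1.2 equiv), −78 to 0 °C; TIPSOTf (1.5 equiv), −78 to 0 °C; aq. NaHCO3, Et3N-deactivated silica
Reagents that add atoms: tert-butyl hydroperoxide (as its lithium salt, supplies the oxygen) CC(C)(C)OO; triisopropylsilyl trifluoromethanesulfonate CC(C)[Si](OS(=O)(=O)C(F)(F)F)(C(C)C)C(C)C
Why: Oxidation of the lithium acetylide by lithium tert-butyl peroxide to the ynolate and O-silylation by the bulky silyl triflate (the standard acetylide-to-siloxyalkyne sequence), the ring ketone being shielded by a quaternary and a fully substituted sp2 carbon and no other acidic hydrogen being present.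

Step 11
Reactants: 10 3-ethoxycyclobutenone carrying ring B; 19 siloxyalkyne carrying ring C
Product: 24 ring-A phenol (C4 OH; C3 CH2–ring B bis-methyl ether; C2 OEt; C1 H; C6 OSi(i-Pr)3; C5 CH2–ring C bis-methyl ether with the propionyl group as silyl enol ether), via vinylketene 20 (not isolated), via 4-vinylcyclobutenone 21 (not isolated), via dienylketene 22 (not isolated), via cyclohexa-2,4-dienone 23 (not isolated)
Conditions: 10 (1.0 equiv), 19 (1.3 equiv), toluene (0.2 M), argon, 80 °C then 110 °C
Reagents that add atoms: none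
Why: Thermal 4π-electrocyclic opening of 10, with the C4 arm rotating outward so that its CH2 stays remote from the ketene and no 1,5-hydrogen shift can occur, gives vinylketene 20, which adds [2+2] to siloxyalkyne 19 to give 21; this opens again to dienylketene 22, which closes to dienone 23 and tautomerises to phenol 24. This is the Danheiser benzannulation of a cyclobutenone with a siloxyalkyne, applied here to a 3-alkoxy-4-alkylcyclobutenone. Ring A is closed by a thermal disrotatory 6π-electrocyclisation: the [2+2] supplies bonds C4–C5 and C6–C1, and the ring-A C3–C4 bond (the C1–C4 bond of the cyclobutenone, broken in the first opening) is re-formed in the closure. No stereocentre is created, because the sp3 carbon of 23 is lost on enolisation. The selectivity needed is the regiochemistry of the [2+2], which the polarisation of the silyl ynol ether secures: its carbon remote from oxygen bonds to the ketene carbonyl carbon, placing the silyloxy group meta and the ring-C arm ortho to the new hydroxyl. The wings should be spectators, since their enol-ether double bonds are tetrasubstituted and deactivated by the dienone and the medium contains neither acid nor base.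

Step 12
Reactants: 24 bis-silylated benzannulation product
Product: 25 ring-A diol (C4 OH and C6 OH; C2 OEt; C1 H; both wings as bis-methyl ethers with free acetyl and propionyl groups)
Conditions: HF·pyridine, pyridine, THF, 0 °C to rt
Reagents that add atoms: none
Why: Fluoride-driven cleavage of the aryl silyl ether and of the silyl enol ether, with buffered HF chosen over Bu4NF so that no phenoxide forms that could add to an enol-ether carbon of a wing.

Step 13
Reactants: 25 ring-A diol
Product: 26 C1-butyryl ring A (C2 OEt; C4 OH and C6 OH; wings as bis-methyl ethers)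
Conditions: butanoyl chloride (1.1 equiv), TiCl4 (3 equiv), CH2Cl2, −78 to −20 °C; aq. NaHCO3
Reagents that add atoms: butanoyl chloride CCCC(=O)Cl
Why: Friedel–Crafts acylation at the single unsubstituted carbon of the phloroglucinol-type ring, which three oxygens activate; any O-butyrate formed first should converge on the same ketone by Fries rearrangement under the same conditions.

Step 14
Reactants: 26 penta-ether
Product: 27 target CNP0325527.0
Conditions: BCl3 (12 equiv), CH2Cl2, −78 to 0 °C; then H2O
Reagents that add atoms: none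
Why: Boron trichloride dealkylation, in which chloride removes the methyl groups of the four boron-complexed vinylogous esters and the ethyl group of the aryl ether chelated to the ortho butyryl carbonyl, without a basic step that could exchange the methylene bridges.

**Compound list**

1 | 1-(2,4,6-trihydroxyphenyl)ethan-1-one | CC(=O)c1c(O)cc(O)cc1O | starting material
2 | 2-acetyl-3,5-dihydroxy-6,6-dimethylcyclohexa-2,4-dien-1-one | CC(=O)C1=C(O)C=C(O)C(C)(C)C1=O | intermediate
3 | benzyl acrylate | C=CC(=O)OCc1ccccc1 | starting material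
4 | benzyl 3-(5-acetyl-2,6-dihydroxy-3,3-dimethyl-4-oxocyclohexa-1,5-dien-1-yl)propanoate | CC(=O)C1=C(O)C(CCC(=O)OCc2ccccc2)=C(O)C(C)(C)C1=O | intermediate
5 | benzyl 3-(5-acetyl-2,6-dimethoxy-3,3-dimethyl-4-oxocyclohexa-1,5-dien-1-yl)propanoate | CC(=O)C1=C(OC)C(CCC(=O)OCc2ccccc2)=C(OC)C(C)(C)C1=O | intermediate
6 | 3-(5-acetyl-2,6-dimethoxy-3,3-dimethyl-4-oxocyclohexa-1,5-dien-1-yl)propanoic acid | CC(=O)C1=C(OC)C(CCC(=O)O)=C(OC)C(C)(C)C1=O | intermediate
7 | ethoxyacetylene | C#COCC | starting material
8 | 3-(5-acetyl-2,6-dimethoxy-3,3-dimethyl-4-oxocyclohexa-1,5-dien-1-yl)propanoyl chloride | CC(=O)C1=C(OC)C(CCC(=O)Cl)=C(OC)C(C)(C)C1=O | intermediate (not isolated)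
9 | ketene from 8 | CC(=O)C1=C(OC)C(CC=C=O)=C(OC)C(C)(C)C1=O | intermediate (not isolated)
10 | 4-[(5-acetyl-2,6-dimethoxy-3,3-dimethyl-4-oxocyclohexa-1,5-dien-1-yl)methyl]-3-ethoxycyclobut-2-en-1-one (racemic) | CCOC1=CC(=O)C1CC2=C(OC)C(C)(C)C(=O)C(C(C)=O)=C2OC | intermediate
11 | 1-(2,4,6-trihydroxyphenyl)propan-1-one | CCC(=O)c1c(O)cc(O)cc1O | starting material
12 | 3,5-dihydroxy-6,6-dimethyl-2-propanoylcyclohexa-2,4-dien-1-one | CCC(=O)C1=C(O)C=C(O)C(C)(C)C1=O | intermediate
13 | propargyl bromide | C#CCBr | starting material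
14 | 3,5-dihydroxy-6,6-dimethyl-2-propanoyl-4-(prop-2-yn-1-yl)cyclohexa-2,4-dien-1-one | CCC(=O)C1=C(O)C(CC#C)=C(O)C(C)(C)C1=O | intermediate
15 | 3,5-dimethoxy-6,6-dimethyl-2-propanoyl-4-(prop-2-yn-1-yl)cyclohexa-2,4-dien-1-one | CCC(=O)C1=C(OC)C(CC#C)=C(OC)C(C)(C)C1=O | intermediate
16 | 3,5-dimethoxy-6,6-dimethyl-4-(prop-2-yn-1-yl)-2-[(Z)-1-(triisopropylsilyloxy)prop-1-en-1-yl]cyclohexa-2,4-dien-1-one | C/C=C(\O[Si](C(C)C)(C(C)C)C(C)C)C1=C(OC)C(CC#C)=C(OC)C(C)(C)C1=O | intermediate
17 | lithium acetylide of 16 | C/C=C(\O[Si](C(C)C)(C(C)C)C(C)C)C1=C(OC)C(CC#[C-])=C(OC)C(C)(C)C1=O.[Li+] | intermediate (not isolated)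
18 | lithium ynolate from 17 | C/C=C(\O[Si](C(C)C)(C(C)C)C(C)C)C1=C(OC)C(CC#C[O-])=C(OC)C(C)(C)C1=O.[Li+] | intermediate (not isolated)
19 | 3,5-dimethoxy-6,6-dimethyl-2-[(Z)-1-(triisopropylsilyloxy)prop-1-en-1-yl]-4-[3-(triisopropylsilyloxy)prop-2-yn-1-yl]cyclohexa-2,4-dien-1-one | C/C=C(\O[Si](C(C)C)(C(C)C)C(C)C)C1=C(OC)C(CC#CO[Si](C(C)C)(C(C)C)C(C)C)=C(OC)C(C)(C)C1=O | intermediate
20 | vinylketene from 10 (ring-B arm trans to the ketene carbon) | O=C=C/C(OCC)=C/CC1=C(OC)C(C)(C)C(=O)C(C(C)=O)=C1OC | intermediate (not isolated)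
21 | 4-vinylcyclobutenone from 20 and 19 | C/C=C(\O[Si](C(C)C)(C(C)C)C(C)C)C1=C(OC)C(CC2=C(O[Si](C(C)C)(C(C)C)C(C)C)C(/C(OCC)=C/CC3=C(OC)C(C)(C)C(=O)C(C(C)=O)=C3OC)C2=O)=C(OC)C(C)(C)C1=O | intermediate (not isolated)
22 | dienylketene from 21 | C/C=C(\O[Si](C(C)C)(C(C)C)C(C)C)C1=C(OC)C(CC(=C=O)/C(O[Si](C(C)C)(C(C)C)C(C)C)=C\C(OCC)=C\CC3=C(OC)C(C)(C)C(=O)C(C(C)=O)=C3OC)=C(OC)C(C)(C)C1=O | intermediate (not isolated)
23 | cyclohexa-2,4-dienone from 22 (racemic) | C/C=C(\O[Si](C(C)C)(C(C)C)C(C)C)C1=C(OC)C(CC2=C(O[Si](C(C)C)(C(C)C)C(C)C)C=C(OCC)C(CC3=C(OC)C(C)(C)C(=O)C(C(C)=O)=C3OC)C2=O)=C(OC)C(C)(C)C1=O | intermediate (not isolated)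
24 | ring-A phenol with C6 silyl ether, C2 ethyl ether, free C1 and both protected wings | C/C=C(\O[Si](C(C)C)(C(C)C)C(C)C)C1=C(OC)C(Cc2c(O[Si](C(C)C)(C(C)C)C(C)C)cc(OCC)c(CC3=C(OC)C(C)(C)C(=O)C(C(C)=O)=C3OC)c2O)=C(OC)C(C)(C)C1=O | intermediate
25 | ring-A diol with C2 ethyl ether, free C1 and both wings as bis-methyl ethers | CCC(=O)C1=C(OC)C(Cc2c(O)cc(OCC)c(CC3=C(OC)C(C)(C)C(=O)C(C(C)=O)=C3OC)c2O)=C(OC)C(C)(C)C1=O | intermediate
26 | C1-butyryl penta-ether | CCCC(=O)c1c(O)c(CC2=C(OC)C(C)(C)C(=O)C(C(=O)CC)=C2OC)c(O)c(CC2=C(OC)C(C)(C)C(=O)C(C(C)=O)=C2OC)c1OCC | intermediate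
27 | CNP0325527.0 | CCCC(=O)c1c(O)c(CC2=C(O)C(C)(C)C(=O)C(C(C)=O)=C2O)c(O)c(CC2=C(O)C(C)(C)C(=O)C(C(=O)CC)=C2O)c1O | target

**Step count**

Total: 14 steps. Longest linear sequence: 9 steps (steps 1–5 or 6–10, then 11–14).

**Steps most likely to fail**

1. Step 11. The vinylketene may be consumed by dimerisation or by addition of the newly formed phenol faster than it is captured by the hindered siloxyalkyne. At 110 °C the new phenol may also add to an enol-ether carbon of a wing with loss of methanol. Fallback: the known base-mediated methylene-bridge assembly, which sets out from 2 and 12 and comes back at 27. Acetylfilicinic acid 2, aqueous formaldehyde (1 equiv) and an excess of purchased 1-(2,4,6-trihydroxyphenyl)butan-1-one F1 in dilute aqueous KOH at 0 °C should give the mono-bridged 1-{3-[(acetylfilicinyl)methyl]-2,4,6-trihydroxyphenyl}butan-1-one F2. After separation from the symmetric by-products, F2 would be condensed in the same way with 12 and formaldehyde at its remaining free ring carbon to give 27. Statistical mixtures and bridge exchange are the price of this route.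

2. Step 13. The Lewis acid may expel a CH2-linked wing from the very electron-rich ring A by ipso attack, or may promote pyran closure of a phenol onto a wing, before acylation is complete. Fallback: a formylation–alkylation–oxidation sequence without a strong Lewis acid, which sets out from 25 and comes back at 26. Vilsmeier–Haack formylation (POCl3, DMF, MeCN, 0 °C; aq. NaOAc) should give the C1 aldehyde F3. Aldehyde-selective addition of n-PrTi(OiPr)3 (from n-PrMgCl and ClTi(OiPr)3, THF, −40 to 0 °C) should give the racemic benzylic alcohol F4. Oxidation with MnO2 in CH2Cl2 should then give 26.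

3. Step 14. The ethyl ether may be cleaved incompletely, or the boron halide may cleave a methylene bridge or cause cyclodehydration, while five ethers are removed at once. Fallback: stepwise nucleophilic dealkylation, which sets out from 26 and comes back at 27. LiI in EtOAc at 60 °C, followed by acidification, should remove the four methyl groups by SN2 attack and give the ring-A ethyl ether of the target F5. MgI2·OEt2 in toluene at 60–80 °C should then remove the ethyl group under chelation by the ortho butyryl carbonyl to give 27.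

**Further compounds**

F1 | step 11 | 1-(2,4,6-trihydroxyphenyl)butan-1-one | CCCC(=O)c1c(O)cc(O)cc1O
F2 | step 11 | 1-{3-[(acetylfilicinyl)methyl]-2,4,6-trihydroxyphenyl}butan-1-one (mono-bridged dimer) | CCCC(=O)c1c(O)cc(O)c(CC2=C(O)C(C)(C)C(=O)C(C(C)=O)=C2O)c1O
F3 | step 13 | C1 aldehyde of 25 | O=Cc1c(O)c(CC2=C(OC)C(C)(C)C(=O)C(C(=O)CC)=C2OC)c(O)c(CC2=C(OC)C(C)(C)C(=O)C(C(C)=O)=C2OC)c1OCC
F4 | step 13 | C1 1-hydroxybutyl compound (racemic) | CCCC(O)c1c(O)c(CC2=C(OC)C(C)(C)C(=O)C(C(=O)CC)=C2OC)c(O)c(CC2=C(OC)C(C)(C)C(=O)C(C(C)=O)=C2OC)c1OCC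
F5 | step 14 | ring-A C2 ethyl ether of the target | CCCC(=O)c1c(O)c(CC2=C(O)C(C)(C)C(=O)C(C(=O)CC)=C2O)c(O)c(CC2=C(O)C(C)(C)C(=O)C(C(C)=O)=C2O)c1OCC
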